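**Strategy.** The route rests on cutting the cyclohexenone ring across C4–C5 and C1–C6. The contiguous stereotriad (C4 oxygen cis to the C5 branch, C6 methyl trans to it) is the ortho-endo pattern of a [4+2] cycloaddition. A Diels–Alder reaction of (E)-1-acetoxybuta-1,3-diene with achiral (E)-3-crotonoyloxazolidin-2-one, catalysed by a divalent copper bis(oxazoline) complex, therefore builds the six-membered carbocycle and all three ring stereocentres in one operation; the imide carbonyl carbon becomes C1'. Afterwards C1 is oxidised, both methoxy groups are installed, and a C1' alkylzinc is joined by Negishi coupling to a separately made (2E,6E,9S,10E)-configured C2'–C12' alkenyl iodide.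

Key step: step 2

Remarks on the chemistry (assumptions):
- Locants follow the target: C1 ketone, C2 and C3 methoxy carbons, C4 carbinol, C5 chain-bearing carbon, C6 methyl-bearing carbon, C1'–C12' side chain.
- Commercial 1-acetoxybuta-1,3-diene is an E/Z mixture; only the E isomer 4 is expected to react, so the mixture is used in excess.
- (R,R)-t-Bu-box is 2,2'-(propane-2,2-diyl)bis[(4R)-4-tert-butyl-4,5-dihydrooxazole]. This enantiomer is chosen from the square-planar chelate model: its tert-butyl group covers the α-Re face of the bound imide.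
- The (S)-enantiomer of the phosphoric acid in step 16 is chosen by analogy: the (R)-acid is expected to give R carbinols from aryl and alkenyl aldehydes.
- The new centres in 9 and 11 are drawn as the expected anti isomers; they are erased in steps 7 and 8.
- Abbreviations: (S)-TRIP is (S)-3,3'-bis(2,4,6-triisopropylphenyl)-1,1'-binaphthyl-2,2'-diyl hydrogen phosphate; SPhos is 2-dicyclohexylphosphino-2',6'-dimethoxybiphenyl; PPTS is pyridinium p-toluenesulfonate; DMA is N,N-dimethylacetamide; TES is triethylsilyl; TBS is tert-butyldimethylsilyl.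

**Ring fragment**

Step 1
Reactants: 1 2-oxazolidinone; 2 (E)-crotonoyl chloride
Product: 3 (E)-3-(but-2-enoyl)oxazolidin-2-one
Conditions: Et3N, LiCl, THF, 0 → 25 °C
Reagents that add atoms: none
Why: Acyl substitution at the acid chloride by the lithium-coordinated carbamate nitrogen (N-acylation of an oxazolidinone) should give the imide without touching the E alkene; no stereocentre is formed.

Step 2
Reactants: 3 (E)-3-(but-2-enoyl)oxazolidin-2-one; 4 (E)-buta-1,3-dien-1-yl acetate
Product: 5 3-{[(1R,2S,6S)-2-acetoxy-6-methylcyclohex-3-en-1-yl]carbonyl}oxazolidin-2-one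
Conditions: [Cu((R,R)-t-Bu-box)](SbF6)2 (10 mol %, from CuCl2, ligand and AgSbF6), 4 (3 equiv), CH2Cl2, 25 °C
Reagents that add atoms: none
Why: Two-point chelation of the imide carbonyls to the square-planar divalent copper centre locks the s-cis enoyl conformer and lowers its LUMO, so the diene adds in a concerted, asynchronous, suprafacial [4+2] cycloaddition; the closest known reaction type is the bis(oxazoline)copper-catalysed Diels–Alder reaction of acyl oxazolidinones with 1-oxygenated butadienes. The six-membered carbocycle is closed by intermolecular cycloaddition, C4–C5 and C1–C6 forming in the same step. C5 is set by the ligand, whose tert-butyl group covers the α-Re face so that the diene should bond to the α-Si face. C4 follows from the endo transition state (imide carbonyl tucked under the diene), which places the acetoxy group cis to the acyl group, and C6 follows from the E geometry of the crotonoyl alkene, carried through stereospecifically as the trans C5/C6 pair. The step needs ortho regiochemistry, endo selectivity and one enantioface; these are secured by the acetoxy donor (largest HOMO coefficient at the unsubstituted terminus, which bonds to the β-carbon), by secondary overlap with the bound imide and by the ligand enantiomer, respectively.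

Step 3
Reactants: 5 Diels–Alder adduct
Product: 6 (1S,5S,6S)-6-(hydroxymethyl)-5-methylcyclohex-2-en-1-ol
Conditions: LiAlH4, THF, 0 °C; aqueous NaOH work-up
Reagents that add atoms: none
Why: Hydride reduction cleaves the exocyclic imide carbonyl to the primary C1' alcohol and the acetate to the C4 alcohol (reductive removal of an oxazolidinone and ester reduction); no ring bond or stereocentre is affected.

Step 4
Reactants: 6 diol
Product: 7 isopropylidene acetal of 6 (cis-fused 1,3-dioxane)
Conditions: 2,2-dimethoxypropane, PPTS (cat.), CH2Cl2, 25 °C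
Reagents that add atoms: 2,2-dimethoxypropane, COC(C)(C)OC
Why: Acid-catalysed transacetalisation ties the cis-disposed C4 and C1' hydroxyls into a six-membered acetal (1,3-diol acetonide formation), masking both oxygens for the oxidant and base steps that follow.

Step 5
Reactants: 7 acetonide
Product: 8 (4S,5S,6R)-4-hydroxy-5-(hydroxymethyl)-6-methylcyclohex-2-en-1-one isopropylidene acetal
Conditions: CrO3, 3,5-dimethylpyrazole, CH2Cl2, −20 °C
Reagents that add atoms: chromium trioxide, O=[Cr](=O)=O
Why: Allylic C–H oxidation by the CrO3–3,5-dimethylpyrazole complex should take place at the unhindered C1 methylene rather than at the ring-fusion C4–H and give the conjugated enone with C2=C3 in place; the acetal is inert and no stereocentre is formed.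

Step 6
Reactants: 8 enone
Product: 9 (2S,3S,4R,5S,6R)-2,3-epoxy ketone (epoxide anti to the C4 oxygen)
Conditions: 30% H2O2, NaOH (cat.), MeOH, 0 °C
Reagents that add atoms: hydrogen peroxide, OO
Why: Conjugate addition of hydroperoxide to C3 and closure of the enolate onto oxygen (Weitz–Scheffer epoxidation) is specific for the electron-poor alkene; attack anti to the C4 oxygen is expected, and both new centres are erased in step 7.

Step 7
Reactants: 9 epoxy ketone
Product: 10 (4R,5S,6R)-2-methoxy enone acetonide
Conditions: NaOMe, MeOH, 50 °C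
Reagents that add atoms: sodium methoxide, [Na+].[O-]C
Why: Methoxide opens the epoxy ketone at C2, which is activated for substitution like an α-halo ketone, and E1cB loss of the C3 hydroxyl restores the enone as its 2-methoxy derivative (base-induced conversion of an α,β-epoxy ketone into an α-alkoxy enone); the trans C5/C6 arrangement is the thermodynamically preferred one, so enolisation at C6 should do no harm.

Step 8
Reactants: 10 2-methoxy enone
Product: 12 (4R,5S,6R)-3-bromo-2-methoxy enone acetonide, via dibromide 11 (not isolated)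
Conditions: Br2, CH2Cl2, 0 °C; then Et3N
Reagents that add atoms: bromine, BrBr
Why: Bromine adds to the enol-ether-like C2=C3 bond, and with Et3N the α-bromo ether at C2 ionises and the C3 proton is lost (bromination–dehydrobromination of an enone), leaving bromine on the β-carbon C3.

Step 9
Reactants: 12 3-bromo-2-methoxy enone
Product: 13 (4R,5S,6R)-2,3-dimethoxy enone acetonide
Conditions: NaOMe, MeOH, 0 → 25 °C
Reagents that add atoms: sodium methoxide, [Na+].[O-]C
Why: Conjugate addition of methoxide to C3 followed by loss of bromide (addition–elimination on a β-halo enone, a vinylogous acyl substitution) should install the second methoxy group.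

Step 10
Reactants: 13 dimethoxy enone acetonide
Product: 14 (4R,5S,6R)-4-hydroxy-5-(hydroxymethyl)-2,3-dimethoxy-6-methylcyclohex-2-en-1-one
Conditions: PPTS, MeOH, 25 °C
Reagents that add atoms: none
Why: Mild acid-catalysed transacetalisation to methanol frees the C4 and C1' hydroxyls, while the vinylogous ester and the dehydration-prone 4-hydroxy enone should survive the weakly acidic medium.

Step 11
Reactants: 14 diol
Product: 15 (4R,5R,6R)-4-hydroxy-5-(iodomethyl)-2,3-dimethoxy-6-methylcyclohex-2-en-1-one
Conditions: I2, PPh3, imidazole, CH2Cl2, 0 °C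
Reagents that add atoms: iodine, [I][I]
Why: The iodophosphonium reagent activates the unhindered primary C1' hydroxyl much faster than the hindered secondary C4 hydroxyl, and iodide displaces the phosphine oxide by SN2 (Appel-type iodination in the Garegg–Samuelsson variant).

Step 12
Reactants: 15 iodo alcohol
Product: 16 (4R,5R,6R)-5-(iodomethyl)-2,3-dimethoxy-6-methyl-4-(triethylsilyloxy)cyclohex-2-en-1-one
Conditions: TESOTf, 2,6-lutidine, CH2Cl2, −78 °C
Reagents that add atoms: triethylsilyl trifluoromethanesulfonate, CC[Si](CC)(CC)OS(=O)(=O)C(F)(F)F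
Why: Silylation of the C4 hydroxyl with a silyl triflate and a hindered pyridine base removes the only acidic proton before the organozinc is made; at −78 °C the ketone should not be enolised.

**Side-chain fragment**

Step 13
Reactants: 17 prop-2-yn-1-ol
Product: 19 (E)-3-iodo-2-methylprop-2-en-1-ol, via alkenylalane 18 (not isolated)
Conditions: Me3Al (3 equiv), Cp2ZrCl2 (25 mol %), CH2Cl2, 0 → 25 °C; then I2, THF, −30 °C
Reagents that add atoms: trimethylaluminium, C[Al](C)C; iodine, [I][I]
Why: Zirconium-catalysed syn methylalumination (Negishi carboalumination) puts methyl on the internal and aluminium on the terminal alkyne carbon, and iodinolysis with retention gives the E alkenyl iodide.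

Step 14
Reactants: 19 iodo allylic alcohol
Product: 20 (E)-tert-butyl[(3-iodo-2-methylprop-2-en-1-yl)oxy]dimethylsilane
Conditions: TBSCl, imidazole, CH2Cl2, 25 °C
Reagents that add atoms: tert-butyldimethylsilyl chloride, CC(C)(C)[Si](C)(C)Cl
Why: Silylation of the primary alcohol (silyl ether formation) protects the future C12' oxygen through the organometallic steps.

Step 15
Reactants: 20 silyl ether
Product: 22 (E)-4-(tert-butyldimethylsilyloxy)-3-methylbut-2-enal, via alkenyllithium 21 (not isolated)
Conditions: t-BuLi (2.1 equiv), Et2O, −78 °C; then DMF, −78 → 0 °C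
Reagents that add atoms: N,N-dimethylformamide, CN(C)C=O
Why: Iodine–lithium exchange with retention of alkene geometry followed by formylation of the alkenyllithium with DMF (Bouveault-type aldehyde synthesis) should give the E enal.

Step 16
Reactants: 22 enal; 23 allenylboronic acid pinacol ester
Product: 24 (4S,5E)-7-(tert-butyldimethylsilyloxy)-6-methylhept-5-en-1-yn-4-ol
Conditions: (S)-TRIP (10 mol %), 4 Å MS, toluene, 0 °C
Reagents that add atoms: none
Why: The chiral phosphoric acid activates the allenylboronate and the aldehyde in a closed six-membered SE2' transition state (asymmetric propargylboration), and the (S)-acid should deliver the propargyl group to the Si face of the enal, giving the 9'S carbinol.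

Step 17
Reactants: 24 homopropargylic alcohol
Product: 25 (4S,5E)-4,7-bis(tert-butyldimethylsilyloxy)-6-methylhept-5-en-1-yne
Conditions: TBSCl, imidazole, DMF, 25 °C
Reagents that add atoms: tert-butyldimethylsilyl chloride, CC(C)(C)[Si](C)(C)Cl
Why: Silylation of the secondary allylic alcohol (silyl ether formation) removes the acidic proton before the carbometalation and coupling steps.

Step 18
Reactants: 25 bis-silyl alkyne
Product: 27 (1E,4S,5E)-4,7-bis(tert-butyldimethylsilyloxy)-1-iodo-2,6-dimethylhepta-1,5-diene, via alkenylalane 26 (not isolated)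
Conditions: Me3Al (2.5 equiv), Cp2ZrCl2 (50 mol %), CH2Cl2, 0 → 25 °C; then I2, THF, −30 °C
Reagents that add atoms: trimethylaluminium, C[Al](C)C; iodine, [I][I]
Why: Negishi carboalumination of the terminal alkyne (syn addition, methyl to the internal carbon) and iodinolysis with retention should give the E trisubstituted alkenyl iodide that becomes C6'=C7'; the silyl ethers and the existing trisubstituted alkene are inert.

Step 19
Reactants: 27 alkenyl iodide; 28 (4-bromobut-1-yn-1-yl)trimethylsilane
Product: 30 (5E,8S,9E)-8,11-bis(tert-butyldimethylsilyloxy)-6,10-dimethyl-1-(trimethylsilyl)undeca-5,9-dien-1-yne, via alkylzinc bromide 29 (not isolated)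
Conditions: 28, Zn dust, I2 (5 mol %), DMA, 80 °C; then 27, Pd(PPh3)4 (5 mol %), THF, 25 → 50 °C
Reagents that add atoms: none
Why: Zinc inserts into the primary C–Br bond, and palladium-catalysed sp3–sp2 Negishi coupling with the alkenyl iodide forms C5'–C6' with retention of the E geometry; the silyl-capped alkyne is a spectator.

Step 20
Reactants: 30 silyl enyne
Product: 31 (5E,8S,9E)-8,11-bis(tert-butyldimethylsilyloxy)-6,10-dimethylundeca-5,9-dien-1-yne
Conditions: K2CO3, MeOH, 25 °C
Reagents that add atoms: none
Why: Methoxide-mediated protodesilylation cleaves only the C(sp)–Si bond and should leave both silyl ethers in place.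

Step 21
Reactants: 31 terminal enyne
Product: 33 (1E,5E,8S,9E)-8,11-bis(tert-butyldimethylsilyloxy)-1-iodo-2,6,10-trimethylundeca-1,5,9-triene, via alkenylalane 32 (not isolated)
Conditions: Me3Al (2.5 equiv), Cp2ZrCl2 (50 mol %), CH2Cl2, 0 → 25 °C; then I2, THF, −30 °C
Reagents that add atoms: trimethylaluminium, C[Al](C)C; iodine, [I][I]
Why: A second Negishi carboalumination–iodinolysis on the terminal alkyne sets the E-configured C2'=C3' alkenyl iodide; the two trisubstituted alkenes do not react under these conditions.

**Union and deprotection**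

Step 22
Reactants: 16 ring iodide; 33 chain alkenyl iodide
Product: 35 tris-silyl ether of the target, via alkylzinc iodide 34 (not isolated)
Conditions: 16, Zn dust (activated with TMSCl and BrCH2CH2Br), DMA, 25 °C; then 33, Pd(OAc)2 (5 mol %), SPhos (10 mol %), THF, 25 → 40 °C
Reagents that add atoms: none
Why: Direct zinc insertion into the primary C–I bond tolerates the ketone and the silyl ether, and palladium-catalysed sp3–sp2 Negishi coupling (oxidative addition to the alkenyl iodide, transmetalation, reductive elimination) forms C1'–C2' with retention of all alkene geometries and without touching the ring stereocentres.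

Step 23
Reactants: 35 tris-silyl ether
Product: 36 CNP0109398.2
Conditions: HF·pyridine, pyridine, THF, 0 → 25 °C
Reagents that add atoms: none
Why: Buffered hydrogen fluoride cleaves the triethylsilyl ether and both tert-butyldimethylsilyl ethers (fluoride-driven desilylation) under conditions mild enough for the allylic alcohols and the 4-hydroxy enone, giving the target.

**Compound list**

1 | 2-oxazolidinone | O=C1NCCO1 | starting material
2 | (E)-crotonoyl chloride | C/C=C/C(Cl)=O | starting material
3 | (E)-3-(but-2-enoyl)oxazolidin-2-one | C/C=C/C(=O)N1CCOC1=O | intermediate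
4 | (E)-buta-1,3-dien-1-yl acetate [(E)-1-acetoxybuta-1,3-diene] | C=C/C=C/OC(C)=O | starting material
5 | 3-{[(1R,2S,6S)-2-acetoxy-6-methylcyclohex-3-en-1-yl]carbonyl}oxazolidin-2-one (target numbering: C4 acetoxy cis to C5 acyl, C6 methyl trans) | C1=C[C@H](OC(C)=O)[C@H](C(=O)N2CCOC2=O)[C@@H](C)C1 | intermediate
6 | (1S,5S,6S)-6-(hydroxymethyl)-5-methylcyclohex-2-en-1-ol | C1=C[C@H](O)[C@H](CO)[C@@H](C)C1 | intermediate
7 | isopropylidene acetal (cis-fused 1,3-dioxane) of (1S,5S,6S)-6-(hydroxymethyl)-5-methylcyclohex-2-en-1-ol | C1=C[C@H](OC(C)(C)OC2)[C@H]2[C@@H](C)C1 | intermediate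
8 | (4S,5S,6R)-4-hydroxy-5-(hydroxymethyl)-6-methylcyclohex-2-en-1-one, 4-O,1'-O-isopropylidene acetal | C1=C[C@H](OC(C)(C)OC2)[C@H]2[C@@H](C)C1=O | intermediate
9 | (2S,3S,4R,5S,6R)-2,3-epoxy-4-hydroxy-5-(hydroxymethyl)-6-methylcyclohexan-1-one, 4-O,1'-O-isopropylidene acetal (epoxide anti to the C4 oxygen) | O=C1[C@H]2O[C@H]2[C@H](OC(C)(C)OC3)[C@H]3[C@H]1C | intermediate
10 | (4R,5S,6R)-4-hydroxy-5-(hydroxymethyl)-2-methoxy-6-methylcyclohex-2-en-1-one, 4-O,1'-O-isopropylidene acetal | COC1=C[C@H](OC(C)(C)OC2)[C@H]2[C@@H](C)C1=O | intermediate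
11 | trans-2,3-dibromide of 10 (2-bromo-2-methoxy, C3 bromine anti to the C4 oxygen; not isolated) | O=C1[C@](OC)(Br)[C@@H](Br)[C@H](OC(C)(C)OC3)[C@H]3[C@H]1C | intermediate
12 | (4R,5S,6R)-3-bromo-4-hydroxy-5-(hydroxymethyl)-2-methoxy-6-methylcyclohex-2-en-1-one, 4-O,1'-O-isopropylidene acetal | COC1=C(Br)[C@H](OC(C)(C)OC2)[C@H]2[C@@H](C)C1=O | intermediate
13 | (4R,5S,6R)-4-hydroxy-5-(hydroxymethyl)-2,3-dimethoxy-6-methylcyclohex-2-en-1-one, 4-O,1'-O-isopropylidene acetal | COC1=C(OC)[C@H](OC(C)(C)OC2)[C@H]2[C@@H](C)C1=O | intermediate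
14 | (4R,5S,6R)-4-hydroxy-5-(hydroxymethyl)-2,3-dimethoxy-6-methylcyclohex-2-en-1-one | COC1=C(OC)[C@H](O)[C@H](CO)[C@@H](C)C1=O | intermediate
15 | (4R,5R,6R)-4-hydroxy-5-(iodomethyl)-2,3-dimethoxy-6-methylcyclohex-2-en-1-one | COC1=C(OC)[C@H](O)[C@H](CI)[C@@H](C)C1=O | intermediate
16 | (4R,5R,6R)-5-(iodomethyl)-2,3-dimethoxy-6-methyl-4-(triethylsilyloxy)cyclohex-2-en-1-one | COC1=C(OC)[C@H](O[Si](CC)(CC)CC)[C@H](CI)[C@@H](C)C1=O | intermediate
17 | prop-2-yn-1-ol | C#CCO | starting material
18 | (E)-[3-(dimethylalumanyl)-2-methylprop-2-en-1-yl]oxy(dimethyl)alane (not isolated) | C[Al](C)OC/C(C)=C/[Al](C)C | intermediate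
19 | (E)-3-iodo-2-methylprop-2-en-1-ol | OC/C(C)=C/I | intermediate
20 | (E)-tert-butyl[(3-iodo-2-methylprop-2-en-1-yl)oxy]dimethylsilane | CC(C)(C)[Si](C)(C)OC/C(C)=C/I | intermediate
21 | (E)-[3-(tert-butyldimethylsilyloxy)-2-methylprop-1-en-1-yl]lithium (not isolated) | CC(C)(C)[Si](C)(C)OC/C(C)=C/[Li] | intermediate
22 | (E)-4-(tert-butyldimethylsilyloxy)-3-methylbut-2-enal | CC(C)(C)[Si](C)(C)OC/C(C)=C/C=O | intermediate
23 | 4,4,5,5-tetramethyl-2-(propa-1,2-dien-1-yl)-1,3,2-dioxaborolane (allenylboronic acid pinacol ester) | C=C=CB1OC(C)(C)C(C)(C)O1 | starting material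
24 | (4S,5E)-7-(tert-butyldimethylsilyloxy)-6-methylhept-5-en-1-yn-4-ol | C#CC[C@H](O)/C=C(\C)CO[Si](C)(C)C(C)(C)C | intermediate
25 | (4S,5E)-4,7-bis(tert-butyldimethylsilyloxy)-6-methylhept-5-en-1-yne | C#CC[C@H](O[Si](C)(C)C(C)(C)C)/C=C(\C)CO[Si](C)(C)C(C)(C)C | intermediate
26 | (1E,4S,5E)-[4,7-bis(tert-butyldimethylsilyloxy)-2,6-dimethylhepta-1,5-dien-1-yl]dimethylalane (not isolated) | C[Al](C)/C=C(\C)C[C@H](O[Si](C)(C)C(C)(C)C)/C=C(\C)CO[Si](C)(C)C(C)(C)C | intermediate
27 | (1E,4S,5E)-4,7-bis(tert-butyldimethylsilyloxy)-1-iodo-2,6-dimethylhepta-1,5-diene | I/C=C(\C)C[C@H](O[Si](C)(C)C(C)(C)C)/C=C(\C)CO[Si](C)(C)C(C)(C)C | intermediate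
28 | (4-bromobut-1-yn-1-yl)trimethylsilane | C[Si](C)(C)C#CCCBr | starting material
29 | [4-(trimethylsilyl)but-3-yn-1-yl]zinc bromide (not isolated) | C[Si](C)(C)C#CCC[Zn]Br | intermediate
30 | (5E,8S,9E)-8,11-bis(tert-butyldimethylsilyloxy)-6,10-dimethyl-1-(trimethylsilyl)undeca-5,9-dien-1-yne | C[Si](C)(C)C#CCC/C=C(\C)C[C@H](O[Si](C)(C)C(C)(C)C)/C=C(\C)CO[Si](C)(C)C(C)(C)C | intermediate
31 | (5E,8S,9E)-8,11-bis(tert-butyldimethylsilyloxy)-6,10-dimethylundeca-5,9-dien-1-yne | C#CCC/C=C(\C)C[C@H](O[Si](C)(C)C(C)(C)C)/C=C(\C)CO[Si](C)(C)C(C)(C)C | intermediate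
32 | (1E,5E,8S,9E)-[8,11-bis(tert-butyldimethylsilyloxy)-2,6,10-trimethylundeca-1,5,9-trien-1-yl]dimethylalane (not isolated) | C[Al](C)/C=C(\C)CC/C=C(\C)C[C@H](O[Si](C)(C)C(C)(C)C)/C=C(\C)CO[Si](C)(C)C(C)(C)C | intermediate
33 | (1E,5E,8S,9E)-8,11-bis(tert-butyldimethylsilyloxy)-1-iodo-2,6,10-trimethylundeca-1,5,9-triene | I/C=C(\C)CC/C=C(\C)C[C@H](O[Si](C)(C)C(C)(C)C)/C=C(\C)CO[Si](C)(C)C(C)(C)C | intermediate
34 | {[(1R,2R,6R)-3,4-dimethoxy-6-methyl-5-oxo-2-(triethylsilyloxy)cyclohex-3-en-1-yl]methyl}zinc iodide (not isolated) | COC1=C(OC)[C@H](O[Si](CC)(CC)CC)[C@H](C[Zn]I)[C@@H](C)C1=O | intermediate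
35 | (4R,5R,6R)-5-[(2E,6E,9S,10E)-9,12-bis(tert-butyldimethylsilyloxy)-3,7,11-trimethyldodeca-2,6,10-trien-1-yl]-2,3-dimethoxy-6-methyl-4-(triethylsilyloxy)cyclohex-2-en-1-one | COC1=C(OC)[C@H](O[Si](CC)(CC)CC)[C@H](C/C=C(\C)CC/C=C(\C)C[C@H](O[Si](C)(C)C(C)(C)C)/C=C(\C)CO[Si](C)(C)C(C)(C)C)[C@@H](C)C1=O | intermediate
36 | CNP0109398.2, (4R,5R,6R)-4-hydroxy-5-[(2E,6E,9S,10E)-9,12-dihydroxy-3,7,11-trimethyldodeca-2,6,10-trien-1-yl]-2,3-dimethoxy-6-methylcyclohex-2-en-1-one | COC1=C(OC)[C@H](O)[C@H](C/C=C(\C)CC/C=C(\C)C[C@H](O)/C=C(\C)CO)[C@@H](C)C1=O | target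

**Count**

Total: 23 steps. Longest linear sequence: 14 steps (steps 1–12, 22 and 23). The side-chain branch (steps 13–21) joins at step 22.

**Steps most likely to fail**

Step 2. The β-methyl group of the dienophile slows the cycloaddition, so diene polymerisation or catalyst deactivation may overtake it, and the higher temperature needed may erode endo and facial selectivity. The fallback replaces Lewis-acid activation by iminium-ion catalysis. It sets out from 4 and returns at 6. Diene 4 and (E)-but-2-enal with (5S)-5-benzyl-2,2,3-trimethylimidazolidin-4-one hydrochloride (20 mol %) in MeCN/H2O at 0–25 °C should react through the (E)-iminium ion, whose α-Re face is covered by the benzyl group, in the same ortho-endo sense to give (1R,2S,6S)-2-acetoxy-6-methylcyclohex-3-ene-1-carbaldehyde F1. This β-acetoxy aldehyde is reduced without purification with LiAlH4 in THF at 0 °C, which converts the formyl group and the acetate into diol 6.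

Step 5. Hydrogen abstraction at the ring-fusion C4–H (allylic and next to oxygen) or transposition of the allyl system may compete with oxidation of the C1 methylene, giving regioisomeric enones or loss of the acetal. The fallback brings the C1 oxygen in with the diene instead of oxidising a C–H bond. It sets out from 3 and returns at 8. Imide 3 and (1E,3E)-buta-1,3-diene-1,4-diyl diacetate under the conditions of step 2 should give the endo adduct 3-{[1,4-diacetoxy-6-methylcyclohex-2-en-5-yl]carbonyl}oxazolidin-2-one F2 (target numbering; both acetoxy groups cis to the C5 acyl group, C6 methyl trans). LiAlH4 in THF should reduce it to the triol 5-(hydroxymethyl)-6-methylcyclohex-2-ene-1,4-diol F3. 2,2-Dimethoxypropane with PPTS should engage only the cis-1,3-related C4 and C1' hydroxyls in a six-membered acetal, giving the 4-O,1'-O-isopropylidene acetal with free C1 allylic alcohol F4. MnO2 in CH2Cl2 should then oxidise this allylic alcohol to enone 8.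

Step 22. Zinc insertion into the β-branched iodide may be slow, and the alkylzinc may be protonated or the alkylpalladium intermediate may undergo β-hydride elimination before the C–C bond forms. The fallback avoids a preformed organometallic by nickel-catalysed reductive cross-electrophile coupling. It sets out from 16 and 33 and returns at 35. Both iodides are combined with NiBr2(dme), 4,4'-di-tert-butyl-2,2'-bipyridine and Mn powder in DMA at 25 °C; the alkyl iodide should enter as a radical and the alkenyl iodide by oxidative addition, giving 35 directly with no new compound F0.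

**Further compounds**

F1 | step 2 | (1R,2S,6S)-2-acetoxy-6-methylcyclohex-3-ene-1-carbaldehyde | C1=C[C@H](OC(C)=O)[C@H](C=O)[C@@H](C)C1
F2 | step 5 | 3-{[1,4-diacetoxy-6-methylcyclohex-2-en-5-yl]carbonyl}oxazolidin-2-one (target numbering; C1 and C4 acetoxy cis to the C5 acyl group, C6 methyl trans) | C1=C[C@H](OC(C)=O)[C@H](C(=O)N2CCOC2=O)[C@@H](C)[C@@H]1OC(C)=O
F3 | step 5 | 5-(hydroxymethyl)-6-methylcyclohex-2-ene-1,4-diol (target numbering; C1 and C4 hydroxyls cis to the C5 hydroxymethyl, C6 methyl trans) | C1=C[C@H](O)[C@H](CO)[C@@H](C)[C@@H]1O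
F4 | step 5 | 4-O,1'-O-isopropylidene acetal of F3 with free C1 allylic hydroxyl | C1=C[C@H](OC(C)(C)OC2)[C@H]2[C@@H](C)[C@@H]1O
F0 | step 22 | none | none
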